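Cuts: the C8'O–acyl bond (glutarate half-ester), C1'–C5 (ketone plus C6 enynyl anion), C2'–CH3 and the C4' oxygen. Then the ring bond C5'–C6', and last the cyclopentene C=C and the two allyl–carbinol bonds.
Feature: in the six-membered ring, quaternary C6' carries CH3 and the oxymethyl carbon C8' and lies between oxygen-bearing C1' and the methylene C5'. This is a 2-(hydroxymethyl)-2-methylcyclohexanone, the product formed when a ring carbon of a 1-(2-methyloxiran-2-yl)cyclopentanol shifts onto the oxirane.
Forward: glycidate plus two allyl groups, metathesis to the five-membered ring, and expansion to the only carbocycle of the target. Then C2' methyl, C4' oxygen, C4' ketal, chain at C1', alkyne reduction, aldehyde, glutarate ester, acid and free enone.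
Stereochemistry: C6' comes from the (R)-glycidate by inversion in the shift, and C1' from C6' by chelate-directed acetylide addition. The glutarate carbinol comes from esterase desymmetrisation, 2Z from the enynol and 4E from trans-hydroalumination.
Key step: step 4

Assumption: abscisic acid numbering is used (ring C1'–C6', chain C1–C5, C8' = oxygenated carbon on C6'). The SMILES places C8' cis to the dienoic acid chain and trans to the C1' hydroxyl (1'R,6'S), and the glutarate carbinol is R.
Assumption: 1 is bought as the R enantiomer.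

Step 1
Reactants: 1 methyl (2R)-2-methyloxirane-2-carboxylate; 2 allylmagnesium bromide
Product: 4 4-[(2R)-2-methyloxiran-2-yl]hepta-1,6-dien-4-ol, via allyl ketone 3 (not isolated)
Conditions: 2 (2.2 equiv), THF, −78 °C
Reagents that add atoms: none
Why: Double Grignard addition to an ester, in which the allyl reagent attacks the carbonyl groups of 1 and of the more electrophilic ketone 3 far faster at −78 °C than it opens the hindered oxirane, so the oxirane stereocentre is left untouched.

Step 2
Reactants: 4 4-[(2R)-2-methyloxiran-2-yl]hepta-1,6-dien-4-ol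
Product: 5 1-[(2R)-2-methyloxiran-2-yl]cyclopent-3-en-1-ol
Conditions: second-generation Grubbs catalyst (H2IMes)(PCy3)Cl2Ru=CHPh (1 mol %), CH2Cl2, 40 °C
Reagents that add atoms: none
Why: Ring-closing metathesis of a diallyl carbinol to a cyclopentene is fast, is driven by loss of ethene and tolerates the free tertiary alcohol and the oxirane.

Step 3
Reactants: 5 1-[(2R)-2-methyloxiran-2-yl]cyclopent-3-en-1-ol
Product: 6 trimethyl({1-[(2R)-2-methyloxiran-2-yl]cyclopent-3-en-1-yl}oxy)silane
Conditions: 1-(trimethylsilyl)imidazole, CH2Cl2, 0 °C to rt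
Reagents that add atoms: 1-(trimethylsilyl)imidazole, C[Si](C)(C)n1ccnc1
Why: Silylation of a hindered tertiary alcohol with a strong neutral silyl donor, chosen because no acid is present that could open the oxirane too early.

Step 4
Reactants: 6 trimethyl({1-[(2R)-2-methyloxiran-2-yl]cyclopent-3-en-1-yl}oxy)silane
Product: 8 (2S)-2-(hydroxymethyl)-2-methylcyclohex-4-en-1-one, via trichlorotitanium alkoxide 7 (not isolated)
Conditions: TiCl4 (1.1 equiv), CH2Cl2, −78 °C, short contact; then pH 7 buffer
Reagents that add atoms: none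
Why: TiCl4 binds the oxirane oxygen and stretches its bond to the fully substituted carbon C6', and the ring C–C bond at the carbinol carbon that stands antiperiplanar to it moves to C6' while the silyloxy carbon becomes the C1' carbonyl with loss of Me3SiCl, which gives alkoxide 7 and, after hydrolysis, 8. The reaction type is the Lewis-acid semipinacol rearrangement of 2,3-epoxy alcohol silyl ethers, also known as the enlargement of 1-(oxiran-2-yl)cycloalkanols to 2-(hydroxymethyl)cycloalkanones. The six-membered ring arises not by a cyclisation but by a one-carbon ring expansion, a 1,2-alkyl shift that inserts C6' between C1' and C5' and forms the C5'–C6' bond. C6' is the only new stereocentre and is dictated by the oxirane carbon of 6, since the migrating carbon arrives on the face opposite the departing oxygen (inversion, R oxirane to S ketone). Cleavage of the tertiary rather than the primary C–O bond follows from the better stabilised positive charge at C6', the two ring methylenes are related by the mirror plane of the cyclopentenol so only one ketone can form, and the push of the silyloxy oxygen favours the carbon shift over a hydride shift from C8' to C6'. The low temperature should keep the shift concerted and limit chloride capture, alkene conjugation and retro-aldol loss of formaldehyde.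

Step 5
Reactants: 8 (2S)-2-(hydroxymethyl)-2-methylcyclohex-4-en-1-one
Product: 9 (2S)-2-{[tert-butyl(diphenyl)silyl]oxymethyl}-2-methylcyclohex-4-en-1-one
Conditions: TBDPSCl, imidazole, CH2Cl2, 0 °C to rt
Reagents that add atoms: tert-butyl(chloro)diphenylsilane, CC(C)(C)[Si](Cl)(c1ccccc1)c1ccccc1
Why: Silyl ether formation on a primary alcohol under weakly basic conditions that should not provoke retro-aldol cleavage, with an acid-stable group chosen to survive the ketalisation in step 9.

Step 6
Reactants: 9 (2S)-2-{[tert-butyl(diphenyl)silyl]oxymethyl}-2-methylcyclohex-4-en-1-one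
Product: 11 (6S)-6-{[tert-butyl(diphenyl)silyl]oxymethyl}-2,6-dimethylcyclohex-3-en-1-one (C2 epimers), via lithium dienolate 10 (not isolated)
Conditions: LiN(iPr)2, THF, −78 °C; MeI, DMPU, −78 to −40 °C
Reagents that add atoms: iodomethane, CI
Why: Kinetic alpha-alkylation of an extended enolate, in which quaternary C6' leaves only the doubly activated C2' proton for the base (any conjugated isomer of 9 gives the same dienolate 10) and such lithium dienolates take iodomethane at the alpha carbon and leave C3'=C4' unconjugated, the new C2' centre being erased in step 7.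

Step 7
Reactants: 11 (6S)-6-{[tert-butyl(diphenyl)silyl]oxymethyl}-2,6-dimethylcyclohex-3-en-1-one
Product: 13 (6S)-6-{[tert-butyl(diphenyl)silyl]oxymethyl}-4-hydroxy-2,6-dimethylcyclohex-2-en-1-one (C4 epimers), via epoxy ketone 12 (not isolated)
Conditions: mCPBA, CH2Cl2, 0 °C; aqueous wash; crude 12, 1,8-diazabicyclo[5.4.0]undec-7-ene (DBU), CH2Cl2, 0 °C to rt
Reagents that add atoms: 3-chloroperoxybenzoic acid, OOC(=O)c1cccc(Cl)c1
Why: Prilezhaev epoxidation of the isolated cis alkene followed by base-induced E1cB opening of the beta,gamma-epoxy ketone places the alkene at C2'=C3' and oxygen at C4' without regiochemical ambiguity, and the C4' carbinol mixture converges in step 8.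

Step 8
Reactants: 13 (6S)-6-{[tert-butyl(diphenyl)silyl]oxymethyl}-4-hydroxy-2,6-dimethylcyclohex-2-en-1-one
Product: 14 (6S)-6-{[tert-butyl(diphenyl)silyl]oxymethyl}-2,6-dimethylcyclohex-2-ene-1,4-dione
Conditions: Dess–Martin periodinane, CH2Cl2, rt
Reagents that add atoms: none
Why: Dess–Martin oxidation of a secondary allylic alcohol to the ene-dione under neutral conditions, with quaternary C6' excluding both epimerisation and aromatisation.

Step 9
Reactants: 14 (6S)-6-{[tert-butyl(diphenyl)silyl]oxymethyl}-2,6-dimethylcyclohex-2-ene-1,4-dione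
Product: 15 (8S)-8-{[tert-butyl(diphenyl)silyl]oxymethyl}-3,3,8,10-tetramethyl-1,5-dioxaspiro[5.5]undec-10-en-9-one
Conditions: 2,2-dimethylpropane-1,3-diol, pyridinium p-toluenesulfonate (cat.), benzene, reflux, Dean–Stark trap
Reagents that add atoms: 2,2-dimethylpropane-1,3-diol, OCC(C)(C)CO
Why: Acid-catalysed ketalisation with water removal should be site-selective for C4', because C1' is shielded by quaternary C6' and the C2' methyl, the behaviour well known for 2,6,6-trimethylcyclohex-2-ene-1,4-dione.

Step 10
Reactants: 15 (8S)-8-{[tert-butyl(diphenyl)silyl]oxymethyl}-3,3,8,10-tetramethyl-1,5-dioxaspiro[5.5]undec-10-en-9-one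
Product: 16 (8S)-8-(hydroxymethyl)-3,3,8,10-tetramethyl-1,5-dioxaspiro[5.5]undec-10-en-9-one
Conditions: Bu4NF, AcOH (one equivalent each), THF, rt
Reagents that add atoms: none
Why: Fluoride cleavage of the silyl ether, buffered with acetic acid so that no free alkoxide accumulates that could lose formaldehyde by retro-aldol reaction, leaves ketal and enone intact.

Step 11
Reactants: 16 (8S)-8-(hydroxymethyl)-3,3,8,10-tetramethyl-1,5-dioxaspiro[5.5]undec-10-en-9-one; 17 (Z)-3-methylpent-2-en-4-yn-1-ol
Product: 20 (8S,9S)-8-(hydroxymethyl)-9-[(3Z)-5-hydroxy-3-methylpent-3-en-1-yn-1-yl]-3,3,8,10-tetramethyl-1,5-dioxaspiro[5.5]undec-10-en-9-ol, via chloromagnesium alkoxide 18 (not isolated), via dilithio enynol 19 (not isolated)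
Conditions: 16, i-PrMgCl (1.0 equiv), THF, −78 °C; separately 17, n-BuLi (2.0 equiv), THF, −78 °C; combine (19 in excess), −78 to 0 °C
Reagents that add atoms: none
Why: Chelation-controlled 1,2-addition of a lithium acetylide to a non-enolisable ketone, in which magnesium ties the C8' alkoxide to the C1' carbonyl oxygen in a six-membered chelate that holds C8' pseudo-equatorial and the C6' methyl pseudo-axial, so the small nucleophile enters on the axial trajectory anti to that methyl and C1' is set with the chain cis to C8' and the hydroxyl trans to it, as in the target.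

Step 12
Reactants: 20 enyne triol
Product: 21 (8S,9R)-8-(hydroxymethyl)-9-[(1E,3Z)-5-hydroxy-3-methylpenta-1,3-dien-1-yl]-3,3,8,10-tetramethyl-1,5-dioxaspiro[5.5]undec-10-en-9-ol
Conditions: NaAlH2(OCH2CH2OMe)2 (excess), THF, 0 °C to rt
Reagents that add atoms: none
Why: Alkoxide-directed trans-hydroalumination of the propargylic alcohol and protonolysis on work-up should give only the 4E alkene and leave the 2Z alkene, the ring alkene and the ketal alone, this being the standard reduction for enynols of this type (the C1' descriptor changes by CIP rank only).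

Step 13
Reactants: 21 diene triol
Product: 22 (2Z,4E)-5-[(8S,9R)-9-hydroxy-8-(hydroxymethyl)-3,3,8,10-tetramethyl-1,5-dioxaspiro[5.5]undec-10-en-9-yl]-3-methylpenta-2,4-dienal
Conditions: activated MnO2 (excess), CH2Cl2, rt
Reagents that add atoms: none
Why: MnO2 oxidises only the dienylic primary alcohol, so the neopentyl C8' hydroxyl and the tertiary C1' hydroxyl stay free and the 2Z geometry should hold under these neutral heterogeneous conditions.

Step 14
Reactants: 23 dimethyl 3-hydroxy-3-methylpentanedioate
Product: 24 (3S)-3-hydroxy-5-methoxy-3-methyl-5-oxopentanoic acid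
Conditions: pig liver esterase, phosphate buffer pH 8, 25 °C
Reagents that add atoms: water, O
Why: Enzymatic desymmetrisation of a prochiral glutarate, in which the esterase hydrolyses one enantiotopic ester group and is known to deliver the S half-ester, the spatial arrangement required in the target (R by CIP once the acid carries the larger alcohol).

Step 15
Reactants: 22 dienal diol; 24 (3S)-3-hydroxy-5-methoxy-3-methyl-5-oxopentanoic acid
Product: 26 1-{[(8S,9R)-9-hydroxy-3,3,8,10-tetramethyl-9-[(1E,3Z)-3-methyl-5-oxopenta-1,3-dien-1-yl]-1,5-dioxaspiro[5.5]undec-10-en-8-yl]methyl} 5-methyl (3R)-3-hydroxy-3-methylpentanedioate, via O-acylisourea 25 (not isolated)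
Conditions: DCC, 4-(dimethylamino)pyridine (DMAP, cat.), CH2Cl2, 0 °C to rt
Reagents that add atoms: none
Why: Steglich esterification, in which only the primary C8' hydroxyl is acylated because the two tertiary alcohols are inert to carbodiimide/DMAP activation, and no stereocentre is affected.

Step 16
Reactants: 26 glutarate ester aldehyde
Product: 27 (2Z,4E)-5-[(8S,9R)-9-hydroxy-8-({[(3R)-3-hydroxy-5-methoxy-3-methyl-5-oxopentanoyl]oxy}methyl)-3,3,8,10-tetramethyl-1,5-dioxaspiro[5.5]undec-10-en-9-yl]-3-methylpenta-2,4-dienoic acid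
Conditions: NaClO2, NaH2PO4, 2-methylbut-2-ene, t-BuOH/H2O, 0 °C to rt
Reagents that add atoms: sodium chlorite, [Na+].[O-]Cl=O
Why: Pinnick oxidation turns the enal into the acid in a mildly acidic buffer with an alkene scavenger for hypochlorite, sparing the alkenes, both esters, the free alcohols and the 2Z geometry.

Step 17
Reactants: 27 ketal acid
Product: 28 (2Z,4E)-5-[(1R,6S)-1-hydroxy-6-({[(3R)-3-hydroxy-5-methoxy-3-methyl-5-oxopentanoyl]oxy}methyl)-2,6-dimethyl-4-oxocyclohex-2-en-1-yl]-3-methylpenta-2,4-dienoic acid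
Conditions: 1 M HCl, THF, 0 °C to rt
Reagents that add atoms: water, O
Why: Acid hydrolysis of the allylic ketal is much faster than attack on the esters or the tertiary alcohols, and because the C8' oxygen is acylated no oxa-Michael closure onto the liberated enone can follow.

Compound list
1 | methyl (2R)-2-methyloxirane-2-carboxylate | COC(=O)[C@@]1(C)CO1 | starting material
2 | allylmagnesium bromide | C=CC[Mg]Br | starting material
3 | 1-[(2R)-2-methyloxiran-2-yl]but-3-en-1-one | C=CCC(=O)[C@@]1(C)CO1 | intermediate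
4 | 4-[(2R)-2-methyloxiran-2-yl]hepta-1,6-dien-4-ol | C=CCC(O)(CC=C)[C@@]1(C)CO1 | intermediate
5 | 1-[(2R)-2-methyloxiran-2-yl]cyclopent-3-en-1-ol | OC1(CC=CC1)[C@@]2(C)CO2 | intermediate
6 | trimethylsilyl ether of 5 | C[Si](C)(C)OC1(CC=CC1)[C@@]2(C)CO2 | intermediate
7 | trichlorotitanium alkoxide of 8 | Cl[Ti](Cl)(Cl)OC[C@]1(C)CC=CCC1=O | intermediate
8 | (2S)-2-(hydroxymethyl)-2-methylcyclohex-4-en-1-one | OC[C@]1(C)CC=CCC1=O | intermediate
9 | (2S)-2-{[tert-butyl(diphenyl)silyl]oxymethyl}-2-methylcyclohex-4-en-1-one | CC(C)(C)[Si](c1ccccc1)(c1ccccc1)OC[C@]1(C)CC=CCC1=O | intermediate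
10 | lithium (6S)-6-{[tert-butyl(diphenyl)silyl]oxymethyl}-6-methylcyclohexa-1,3-dien-1-olate | CC(C)(C)[Si](c1ccccc1)(c1ccccc1)OC[C@]1(C)CC=CC=C1O[Li] | intermediate
11 | (6S)-6-{[tert-butyl(diphenyl)silyl]oxymethyl}-2,6-dimethylcyclohex-3-en-1-one, C2 epimers | CC(C)(C)[Si](c1ccccc1)(c1ccccc1)OC[C@]1(C)CC=CC(C)C1=O | intermediate
12 | (4S)-4-{[tert-butyl(diphenyl)silyl]oxymethyl}-2,4-dimethyl-7-oxabicyclo[4.1.0]heptan-3-one, isomers at the other centres | CC(C)(C)[Si](c1ccccc1)(c1ccccc1)OC[C@]1(C)CC2OC2C(C)C1=O | intermediate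
13 | (6S)-6-{[tert-butyl(diphenyl)silyl]oxymethyl}-4-hydroxy-2,6-dimethylcyclohex-2-en-1-one, C4 epimers | CC(C)(C)[Si](c1ccccc1)(c1ccccc1)OC[C@]1(C)CC(O)C=C(C)C1=O | intermediate
14 | (6S)-6-{[tert-butyl(diphenyl)silyl]oxymethyl}-2,6-dimethylcyclohex-2-ene-1,4-dione | CC(C)(C)[Si](c1ccccc1)(c1ccccc1)OC[C@]1(C)CC(=O)C=C(C)C1=O | intermediate
15 | (8S)-8-{[tert-butyl(diphenyl)silyl]oxymethyl}-3,3,8,10-tetramethyl-1,5-dioxaspiro[5.5]undec-10-en-9-one | CC(C)(C)[Si](c1ccccc1)(c1ccccc1)OC[C@]1(C)CC2(OCC(C)(C)CO2)C=C(C)C1=O | intermediate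
16 | (8S)-8-(hydroxymethyl)-3,3,8,10-tetramethyl-1,5-dioxaspiro[5.5]undec-10-en-9-one | OC[C@]1(C)CC2(OCC(C)(C)CO2)C=C(C)C1=O | intermediate
17 | (Z)-3-methylpent-2-en-4-yn-1-ol | C#C/C(C)=C\CO | starting material
18 | chloromagnesium alkoxide of 16 | Cl[Mg]OC[C@]1(C)CC2(OCC(C)(C)CO2)C=C(C)C1=O | intermediate
19 | O,C-dilithio derivative of 17 | [Li]C#C/C(C)=C\CO[Li] | intermediate
20 | (8S,9S)-8-(hydroxymethyl)-9-[(3Z)-5-hydroxy-3-methylpent-3-en-1-yn-1-yl]-3,3,8,10-tetramethyl-1,5-dioxaspiro[5.5]undec-10-en-9-ol | OC[C@]1(C)CC2(OCC(C)(C)CO2)C=C(C)[C@]1(O)C#C/C(C)=C\CO | intermediate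
21 | (8S,9R)-8-(hydroxymethyl)-9-[(1E,3Z)-5-hydroxy-3-methylpenta-1,3-dien-1-yl]-3,3,8,10-tetramethyl-1,5-dioxaspiro[5.5]undec-10-en-9-ol | OC[C@]1(C)CC2(OCC(C)(C)CO2)C=C(C)[C@]1(O)/C=C/C(C)=C\CO | intermediate
22 | (2Z,4E)-5-[(8S,9R)-9-hydroxy-8-(hydroxymethyl)-3,3,8,10-tetramethyl-1,5-dioxaspiro[5.5]undec-10-en-9-yl]-3-methylpenta-2,4-dienal | OC[C@]1(C)CC2(OCC(C)(C)CO2)C=C(C)[C@]1(O)/C=C/C(C)=C\C=O | intermediate
23 | dimethyl 3-hydroxy-3-methylpentanedioate | COC(=O)CC(C)(O)CC(=O)OC | starting material
24 | (3S)-3-hydroxy-5-methoxy-3-methyl-5-oxopentanoic acid | COC(=O)C[C@@](C)(O)CC(=O)O | intermediate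
25 | O-acylisourea from 24 and DCC | COC(=O)C[C@@](C)(O)CC(=O)OC(=NC1CCCCC1)NC1CCCCC1 | intermediate
26 | C8' (3R)-glutarate ester of 22 (aldehyde, ketal) | COC(=O)C[C@@](C)(O)CC(=O)OC[C@]1(C)CC2(OCC(C)(C)CO2)C=C(C)[C@]1(O)/C=C/C(C)=C\C=O | intermediate
27 | dienoic acid from 26 (ketal) | COC(=O)C[C@@](C)(O)CC(=O)OC[C@]1(C)CC2(OCC(C)(C)CO2)C=C(C)[C@]1(O)/C=C/C(C)=C\C(=O)O | intermediate
28 | CNP0274837.1, (1'R,6'S,3R; 2Z,4E) | COC(=O)C[C@@](C)(O)CC(=O)OC[C@]1(C)CC(=O)C=C(C)[C@]1(O)/C=C/C(C)=C\C(=O)O | target

Total step count: 17. Longest linear sequence: 16 (steps 1–13 and 15–17).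

Steps most likely to fail

Step 4. Three processes are at risk. Chloride may capture the activated oxirane. Ionisation to an open tertiary cation may erode configuration or allow a hydride shift from C8'. The beta-hydroxy ketone may undergo retro-aldol cleavage or alkene conjugation during work-up. The fallback sets out from 5 and comes back at 9. The free epoxy alcohol 5 is heated with Al(OiPr)3 in i-PrOH, a tandem semipinacol rearrangement/Meerwein–Ponndorf–Verley reduction. The aluminium alkoxide of the carbinol activates the oxirane internally, so no nucleophilic halide is present. The same C5'–C6' shift should occur with inversion, and the ketone is reduced in the same flask to the stable diol (2S)-2-(hydroxymethyl)-2-methylcyclohex-4-en-1-ol F1. Selective silylation of the primary hydroxyl (TBDPSCl, imidazole) gives (6S)-6-{[tert-butyl(diphenyl)silyl]oxymethyl}-6-methylcyclohex-3-en-1-ol F2. Dess–Martin oxidation of F2 gives 9.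

Step 11. Facial selectivity may be poor if the chelate is loosened by THF and by the polar dianion. The triply anionic mixture may also react sluggishly, or the alkoxide may lose formaldehyde. The fallback sets out from 16 and comes back at 20, and it joins the chain in two stages. Excess ethynylmagnesium bromide in THF/toluene first forms the bromomagnesium alkoxide of 16 F3. This all-magnesium chelate then takes up the small monoanionic nucleophile on the same face. The product is (8S,9R)-9-ethynyl-8-(hydroxymethyl)-3,3,8,10-tetramethyl-1,5-dioxaspiro[5.5]undec-10-en-9-ol F4, a compact diol at which any C1' epimer should be removable. Sonogashira coupling of F4 with (Z)-3-iodobut-2-en-1-ol (I/C(C)=C\CO; Pd(PPh3)4, CuI, Et3N) forms the C4–C3 bond with retention of the alkene geometry and gives 20.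

Step 15. Acylation of the neopentyl C8' hydroxyl may be slow. The activated beta-hydroxy acid could then rearrange to the N-acylurea, dehydrate or cyclise through its own tertiary hydroxyl. The fallback sets out from 24 (with 22) and comes back at 26, and it masks that hydroxyl. Et3SiCl and imidazole in DMF give triethylsilyl (3R)-5-methoxy-3-methyl-5-oxo-3-(triethylsilyloxy)pentanoate F5. Brief treatment with K2CO3 in aqueous MeOH frees (3S)-5-methoxy-3-methyl-5-oxo-3-(triethylsilyloxy)pentanoic acid F6. Yamaguchi activation (2,4,6-trichlorobenzoyl chloride, Et3N) gives the mixed 2,4,6-trichlorobenzoic anhydride of F6 F7. With 22 and DMAP in toluene, F7 gives the O-triethylsilyl ether of 26 F8. HF·pyridine buffered with pyridine in THF removes the silyl group and gives 26.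

Further compounds
F1 | step 4 | (2S)-2-(hydroxymethyl)-2-methylcyclohex-4-en-1-ol (carbinol epimers) | OC[C@]1(C)CC=CCC1O
F2 | step 4 | (6S)-6-{[tert-butyl(diphenyl)silyl]oxymethyl}-6-methylcyclohex-3-en-1-ol (carbinol epimers) | CC(C)(C)[Si](c1ccccc1)(c1ccccc1)OC[C@]1(C)CC=CCC1O
F3 | step 11 | bromomagnesium alkoxide of 16 | Br[Mg]OC[C@]1(C)CC2(OCC(C)(C)CO2)C=C(C)C1=O
F4 | step 11 | (8S,9R)-9-ethynyl-8-(hydroxymethyl)-3,3,8,10-tetramethyl-1,5-dioxaspiro[5.5]undec-10-en-9-ol | OC[C@]1(C)CC2(OCC(C)(C)CO2)C=C(C)[C@]1(O)C#C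
F5 | step 15 | triethylsilyl (3R)-5-methoxy-3-methyl-5-oxo-3-(triethylsilyloxy)pentanoate | COC(=O)C[C@@](C)(O[Si](CC)(CC)CC)CC(=O)O[Si](CC)(CC)CC
F6 | step 15 | (3S)-5-methoxy-3-methyl-5-oxo-3-(triethylsilyloxy)pentanoic acid | COC(=O)C[C@@](C)(O[Si](CC)(CC)CC)CC(=O)O
F7 | step 15 | mixed 2,4,6-trichlorobenzoic anhydride of F6 | COC(=O)C[C@@](C)(O[Si](CC)(CC)CC)CC(=O)OC(=O)c1c(Cl)cc(Cl)cc1Cl
F8 | step 15 | O-triethylsilyl ether of 26 | COC(=O)C[C@@](C)(O[Si](CC)(CC)CC)CC(=O)OC[C@]1(C)CC2(OCC(C)(C)CO2)C=C(C)[C@]1(O)/C=C/C(C)=C\C=O
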